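**Retrosynthetic overview**
1. Last operation: fluoride removal of two silyl groups, one on C14–OH and one on the tertiary OH of the 9-ester.
2. Key disconnection C7–C8: the ten-membered ring is closed by a radical addition–fragmentation. A C8 α-isobutyryloxy radical (C8 aldehyde + i-PrCOI) attacks C7 of an α-(mesylmethyl)butenolide and MeSO2• leaves. This one step sets C7 and C8, installs the 8-ester and frees the C11=C13 methylene.
3. Ring order: the butenolide is made first (C6–OH esterified with 2-(mesylmethyl)acrylic acid, then ring-closing metathesis). The carbocycle is made second.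
4. C3–C4: B-alkyl Suzuki coupling of a diene (C1–C3, C8–C10, C14) with a (Z)-alkenyl iodide (C4–C7, C15).
5. C9 comes from a Nozaki–Hiyama–Kishi addition to (R)-glyceraldehyde acetonide, whose CH2O carbon is later cut off to give the C8 aldehyde. C6 comes from catalytic asymmetric propynylation of crotonaldehyde.

Assumption: positions use germacrane numbering (C1–C15, lactone C6–O–C12), and the ProPhenol enantiomer used is the one that adds the alkynyl group to the Re face of crotonaldehyde (taken as (R,R); both enantiomers are sold).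

**Step 1**
Reactants: 1 vinyl bromide; 2 propargyl alcohol
Product: 3 pent-4-en-2-yn-1-ol
Conditions: PdCl2(PPh3)2 (2 mol %), CuI (4 mol %), i-Pr2NH, THF, 0 °C to rt
Reagents that add atoms: none
Why: Sonogashira coupling joins the alkenyl bromide to the terminal alkyne without touching the free alcohol; no stereocentre is formed.

**Step 2**
Reactants: 3 pent-4-en-2-yn-1-ol
Product: 5 (2Z)-2-iodopenta-2,4-dien-1-ol, via vinylstannane 4 (not isolated)
Conditions: [Cp*RuCl]4 (2 mol %), Bu3SnH (slow addition), CH2Cl2, rt; then I2, −78 to 0 °C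
Reagents that add atoms: tributyltin hydride, CCCC[SnH](CCCC)CCCC (tin is in 4 only); iodine, II
Why: Hydroxyl-directed ruthenium-catalysed trans-hydrostannation (O–H···Cl–Ru hydrogen bond) puts tin on the alkyne carbon next to CH2OH and adds H and Sn anti, so the vinyl group ends cis to tin, and tin–iodine exchange keeps this Z geometry (future C1=C10 with C2 cis to C9).

**Step 3**
Reactants: 5 (2Z)-2-iodopenta-2,4-dien-1-ol
Product: 6 tert-butyl{[(2Z)-2-iodopenta-2,4-dien-1-yl]oxy}diphenylsilane
Conditions: TBDPSCl, imidazole, CH2Cl2, 0 °C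
Reagents that add atoms: tert-butylchlorodiphenylsilane, CC(C)(C)[Si](Cl)(c1ccccc1)c1ccccc1
Why: Standard silylation of the primary allylic alcohol; TBDPS is chosen because it must later survive H5IO6 and the acyl iodide.

**Step 4**
Reactants: 6 iodo diene silyl ether; 7 (R)-2,2-dimethyl-1,3-dioxolane-4-carbaldehyde
Product: 8 anti dienol (1S,2Z)-2-[(tert-butyldiphenylsilyloxy)methyl]-1-[(4R)-2,2-dimethyl-1,3-dioxolan-4-yl]penta-2,4-dien-1-ol
Conditions: CrCl2 (4 equiv), NiCl2 (1 mol %), DMF, rt
Reagents that add atoms: none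
Why: Nozaki–Hiyama–Kishi reaction: the alkenylchromium reagent forms with retention of alkene geometry and adds in the polar Felkin–Anh sense (anti to the dioxolane C–O bond) to give the 1,2-anti alcohol, which is the (9S) centre, and the minor syn epimer is removed by chromatography.

**Step 5**
Reactants: 9 2-hydroxy-2-methylpropanoic acid
Product: 11 2-methyl-2-(triethylsilyloxy)propanoic acid, via bis-silyl derivative 10 (not isolated)
Conditions: TESCl (2.2 equiv), imidazole, DMF, rt; then THF–H2O, 0 °C, pH 4 work-up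
Reagents that add atoms: chlorotriethylsilane, CC[Si](Cl)(CC)CC
Why: Exhaustive silylation followed by selective hydrolysis of the far more labile silyl ester leaves the hindered tertiary TES ether; no stereocentre is involved.

**Step 6**
Reactants: 8 anti dienol; 11 TES-protected acid
Product: 12 diene ester (8 acylated on O9 by the 2-methyl-2-(triethylsilyloxy)propanoyl group; 9S; dioxolane 4R; 2Z)
Conditions: 2-methyl-6-nitrobenzoic anhydride (MNBA), DMAP, Et3N, CH2Cl2, rt to 40 °C
Reagents that add atoms: none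
Why: Shiina esterification (mixed anhydride, acyl transfer by DMAP) copes with a hindered acid and a hindered alcohol and acylates O9 with retention at C9.

**Step 7**
Reactants: 13 propyne; 14 (E)-crotonaldehyde
Product: 16 (2E,4S)-hept-2-en-5-yn-4-ol, via alkynylzinc 15 (not isolated)
Conditions: (R,R)-ProPhenol (10 mol %), Me2Zn (3 equiv), P(O)Ph3 (20 mol %), toluene, 0 °C; aq NH4Cl
Reagents that add atoms: dimethylzinc, C[Zn]C (zinc and methyl are in 15 only)
Why: Catalytic asymmetric alkynylation of an enal by the dinuclear zinc–ProPhenol catalyst adds the alkynylzinc 1,2 to the Re face and sets the C6 carbinol as (S), which becomes 6R in the lactone by a priority change only.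

**Step 8**
Reactants: 16 (2E,4S)-hept-2-en-5-yn-4-ol
Product: 18 (2E,4S,5Z)-6-iodohepta-2,5-dien-4-ol, via alkenylalanate 17 (not isolated)
Conditions: NaAlH2(OCH2CH2OMe)2 (Red-Al, 1.6 equiv), Et2O, 0 °C to rt; EtOAc; then I2, THF, −78 °C
Reagents that add atoms: sodium bis(2-methoxyethoxy)aluminium dihydride, [Na+].[AlH2-](OCCOC)OCCOC (its atoms are in 17 only); iodine, II
Why: Alkoxide-directed trans-hydroalumination of the propargylic alcohol gives the five-membered alanate with aluminium on the distal carbon, and iodinolysis with retention gives the (Z)-iodide in which iodine (the future C3 site) is cis to C6; the isolated propenyl group is inert.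

**Step 9**
Reactants: 12 diene ester; 18 (Z)-alkenyl iodide
Product: 20 triene alcohol (propenyl–C6H(OH)–C5H=C4(Me)–C3H2–C2H2–C1H=C10(CH2OTBDPS)–C9H(O-acyl)–dioxolane; 6S; 9S; dioxolane 4R; 4Z; 1(10)Z), via alkylborane 19 (not isolated)
Conditions: 12, 9-BBN-H (1.2 equiv), THF, rt; then aq Cs2CO3, 18, Pd(dppf)Cl2 (5 mol %), AsPh3, DMF, rt
Reagents that add atoms: 9-BBN-H, [H]B1C2CCCC1CCC2 (the boron bicycle is in 19 only)
Why: B-alkyl Suzuki–Miyaura coupling: 9-BBN-H adds only to the monosubstituted terminus of the diene (boron on C3) and the alkylborane couples with the alkenyl iodide with retention, which fixes the 4Z alkene while the free OH, the esters and the acetonide are tolerated.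

**Step 10**
Reactants: 21 2-(bromomethyl)acrylic acid; 22 sodium methanesulfinate
Product: 23 2-[(methylsulfonyl)methyl]acrylic acid
Conditions: MeOH, 50 °C; acidic work-up
Reagents that add atoms: none
Why: S-alkylation of the soft sulfinate by the allylic bromide (SN2 or degenerate SN2′) gives the allyl sulfone; no stereocentre is involved.

**Step 11**
Reactants: 20 triene alcohol; 23 sulfonyl acrylic acid
Product: 24 sulfonylacrylate ester of 20 (O6 acylated; 6S; 9S)
Conditions: MNBA, DMAP (cat.), Et3N, CH2Cl2, 0 °C to rt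
Reagents that add atoms: none
Why: Shiina esterification of the only free hydroxyl occurs with retention at C6, and reversible DMAP addition to the sulfonylacrylate is degenerate and harmless.

**Step 12**
Reactants: 24 sulfonylacrylate ester
Product: 25 butenolide (5R)-3-[(methylsulfonyl)methyl]furan-2(5H)-one carrying the C5–C10 chain on C6 (9S; dioxolane 4R; 4Z; 1(10)Z)
Conditions: second-generation Hoveyda–Grubbs catalyst (10 mol %), 1,4-benzoquinone (20 mol %), toluene (5 mM), 80 °C, argon sparge
Reagents that add atoms: none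
Why: Ring-closing metathesis: the catalyst loads on the disubstituted propenyl group and closes the five-membered ring onto the 1,1-disubstituted acrylate with loss of propene, the two trisubstituted alkenes are too hindered to react, and C6 is untouched.

**Step 13**
Reactants: 25 butenolide
Product: 27 C8 aldehyde (6R; 9S), via diol 26 (not isolated)
Conditions: H5IO6 (1.6 equiv), EtOAc, 0 °C to rt; used crude at once
Reagents that add atoms: none
Why: Periodic acid hydrolyses the terminal acetonide and cleaves the resulting 1,2-diol in the same flask (Malaprade glycol cleavage), which deletes the auxiliary stereocentre and gives the α-acyloxy aldehyde under acidic, non-epimerising conditions.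

**Step 14 (key step)**
Reactants: 27 C8 aldehyde; 28 isobutyryl chloride
Product: 31 bis-silyl macrocycle (6R,7S,8S,9S)-8-isobutyryloxy-9-[2-methyl-2-(triethylsilyloxy)propanoyloxy]-14-(tert-butyldiphenylsilyloxy)germacra-1(10)Z,4Z,11(13)-trien-6,12-olide, via isobutyryl iodide 29 (not isolated), via iodo ester 30 (not isolated)
Conditions: 28, NaI, MeCN, 0 °C, dark; 27, ZnI2 (5 mol %), CH2Cl2, −20 °C; then into Mn2(CO)10 (1.1 equiv), 2,6-di-tert-butyl-4-methylpyridine (0.3 equiv), PhH (1 mM), blue LED, 15 °C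
Reagents that add atoms: sodium iodide, [Na+].[I-] (iodine is in 29 and 30 only)
Why: Proposed new method: i-PrCOI adds to the aldehyde to give the 1-iodoalkyl ester 30, photogenerated •Mn(CO)5 abstracts iodine, the nucleophilic C8 α-acyloxy radical closes the ten-membered ring by attacking the electron-poor C7 of the butenolide, and the C11 radical then expels MeSO2• (taken up by manganese) to unveil the exocyclic methylene; C7 is set by attack anti to the C5 side chain on C6 (trans-lactone) and C8 by bond formation anti to the C9–O bond in the A1,3-minimised rotamer (8,9-threo), while A1,3 strain across the two Z-alkenes pre-folds the chain, holds C8 away from the C2–H bonds, and the apolar solvent and low temperature slow the 1,2-acyloxy shift; the closest known reaction types are visible-light manganese-carbonyl generation of α-acyloxy radicals from aldehydes and acyl iodides, addition–fragmentation (SH2′) allylation of β-acyloxy glycosyl radicals with 2-carboalkoxyallyl sulfones, and endo radical macrocyclisation onto enoates.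

**Step 15**
Reactants: 31 bis-silyl macrocycle
Product: 32 target CNP0220567.2
Conditions: HF·pyridine, pyridine, THF, 0 °C to rt
Reagents that add atoms: none
Why: Buffered fluoride desilylation removes both silyl groups without acyl migration, lactone opening or conjugate addition to the methylene lactone, and no stereocentre is touched.

**Compound list**
1 | vinyl bromide | C=CBr | starting material
2 | propargyl alcohol | C#CCO | starting material
3 | pent-4-en-2-yn-1-ol | C=CC#CCO | intermediate
4 | (2Z)-2-(tributylstannyl)penta-2,4-dien-1-ol | C=C/C=C(/CO)[Sn](CCCC)(CCCC)CCCC | intermediate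
5 | (2Z)-2-iodopenta-2,4-dien-1-ol | C=C/C=C(/CO)I | intermediate
6 | tert-butyl{[(2Z)-2-iodopenta-2,4-dien-1-yl]oxy}diphenylsilane | C=C/C=C(/CO[Si](c1ccccc1)(c1ccccc1)C(C)(C)C)I | intermediate
7 | (R)-2,2-dimethyl-1,3-dioxolane-4-carbaldehyde | O=C[C@H]1COC(C)(C)O1 | starting material
8 | anti dienol (1S,2Z; dioxolane 4R) | C=C/C=C(/CO[Si](c1ccccc1)(c1ccccc1)C(C)(C)C)[C@H](O)[C@H]1COC(C)(C)O1 | intermediate
9 | 2-hydroxy-2-methylpropanoic acid | CC(C)(O)C(=O)O | starting material
10 | triethylsilyl 2-methyl-2-(triethylsilyloxy)propanoate | CC(C)(O[Si](CC)(CC)CC)C(=O)O[Si](CC)(CC)CC | intermediate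
11 | 2-methyl-2-(triethylsilyloxy)propanoic acid | CC(C)(O[Si](CC)(CC)CC)C(=O)O | intermediate
12 | diene ester (9S; dioxolane 4R; 2Z) | C=C/C=C(/CO[Si](c1ccccc1)(c1ccccc1)C(C)(C)C)[C@H](OC(=O)C(C)(C)O[Si](CC)(CC)CC)[C@H]1COC(C)(C)O1 | intermediate
13 | propyne | CC#C | starting material
14 | (E)-crotonaldehyde | C/C=C/C=O | starting material
15 | methyl(prop-1-yn-1-yl)zinc | C[Zn]C#CC | intermediate
16 | (2E,4S)-hept-2-en-5-yn-4-ol | C/C=C/[C@H](O)C#CC | intermediate
17 | sodium cyclic alkenylalanate of 16 (five-membered O–Al–C4=C5–C6 ring) | C/C=C/[C@H]1C=C(C)[Al-](OCCOC)(OCCOC)O1.[Na+] | intermediate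
18 | (2E,4S,5Z)-6-iodohepta-2,5-dien-4-ol | C/C=C/[C@H](O)/C=C(/C)I | intermediate
19 | B-alkyl-9-BBN from 12 (boron on C3) | C1CC2CCCC(C1)B2CC/C=C(/CO[Si](c1ccccc1)(c1ccccc1)C(C)(C)C)[C@H](OC(=O)C(C)(C)O[Si](CC)(CC)CC)[C@H]1COC(C)(C)O1 | intermediate
20 | triene alcohol (6S; 9S; 4Z; 1(10)Z) | C/C=C/[C@H](O)/C=C(/C)CC/C=C(/CO[Si](c1ccccc1)(c1ccccc1)C(C)(C)C)[C@H](OC(=O)C(C)(C)O[Si](CC)(CC)CC)[C@H]1COC(C)(C)O1 | intermediate
21 | 2-(bromomethyl)acrylic acid | C=C(CBr)C(=O)O | starting material
22 | sodium methanesulfinate | CS(=O)[O-].[Na+] | starting material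
23 | 2-[(methylsulfonyl)methyl]acrylic acid | C=C(CS(C)(=O)=O)C(=O)O | intermediate
24 | sulfonylacrylate ester of 20 | C/C=C/[C@H](OC(=O)C(=C)CS(C)(=O)=O)/C=C(/C)CC/C=C(/CO[Si](c1ccccc1)(c1ccccc1)C(C)(C)C)[C@H](OC(=O)C(C)(C)O[Si](CC)(CC)CC)[C@H]1COC(C)(C)O1 | intermediate
25 | α-(mesylmethyl)butenolide (6R; 9S; dioxolane 4R) | CS(=O)(=O)CC1=C[C@H](OC1=O)/C=C(/C)CC/C=C(/CO[Si](c2ccccc2)(c2ccccc2)C(C)(C)C)[C@H](OC(=O)C(C)(C)O[Si](CC)(CC)CC)[C@H]2COC(C)(C)O2 | intermediate
26 | butenolide 1,2-diol | CS(=O)(=O)CC1=C[C@H](OC1=O)/C=C(/C)CC/C=C(/CO[Si](c2ccccc2)(c2ccccc2)C(C)(C)C)[C@H](OC(=O)C(C)(C)O[Si](CC)(CC)CC)[C@H](O)CO | intermediate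
27 | butenolide C8 aldehyde (6R; 9S) | CS(=O)(=O)CC1=C[C@H](OC1=O)/C=C(/C)CC/C=C(/CO[Si](c2ccccc2)(c2ccccc2)C(C)(C)C)[C@H](OC(=O)C(C)(C)O[Si](CC)(CC)CC)C=O | intermediate
28 | isobutyryl chloride | CC(C)C(=O)Cl | starting material
29 | isobutyryl iodide | CC(C)C(=O)I | intermediate
30 | 1-iodoalkyl isobutyrate (both C8 epimers) | CS(=O)(=O)CC1=C[C@H](OC1=O)/C=C(/C)CC/C=C(/CO[Si](c2ccccc2)(c2ccccc2)C(C)(C)C)[C@H](OC(=O)C(C)(C)O[Si](CC)(CC)CC)C(I)OC(=O)C(C)C | intermediate
31 | bis-silyl macrocycle (6R,7S,8S,9S) | C=C1C(=O)O[C@@H]2/C=C(/C)CC/C=C(/CO[Si](c3ccccc3)(c3ccccc3)C(C)(C)C)[C@H](OC(=O)C(C)(C)O[Si](CC)(CC)CC)[C@@H](OC(=O)C(C)C)[C@@H]12 | intermediate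
32 | CNP0220567.2 (6R,7S,8S,9S; 1(10)Z; 4Z) | C=C1C(=O)O[C@@H]2/C=C(/C)CC/C=C(/CO)[C@H](OC(=O)C(C)(C)O)[C@@H](OC(=O)C(C)C)[C@@H]12 | target

**Totals:** the route has 15 steps. The longest linear sequence is 11 steps (1, 2, 3, 4, 6, 9, 11, 12, 13, 14, 15).

**Three steps most likely to fail**

**Step 14.** Closure of the ten-membered ring may be slower than hydrogen transfer from C2–H or the 1,2-acyloxy shift to the allylic C9 radical. The tether may also force the cis-lactone.
- This fallback sets out from 12 and 18 and returns at 31. The same radical C7–C8 bond is made between two fragments at 0.2 M, and the ring is closed afterwards at C3–C4.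
- 18 and 23 are joined (MNBA, DMAP) to the iodo-dienyl sulfonylacrylate F1. Ring-closing metathesis turns this into the iodoalkenyl butenolide F2.
- H5IO6 converts 12 through the diene diol F3 into the diene aldehyde F4.
- 29 adds to F4 to give the diene iodo ester F5. Mn2(CO)10 under blue light with 1.5 equiv of F2 then gives the seco methylene lactone F6. Here the radical meets a free 5-substituted butenolide, so attack anti to the C6 substituent is the normal outcome, and the high concentration outruns the unimolecular side reactions.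
- 9-BBN-H adds to the terminal vinyl group, which is faster than the electron-poor methylene lactone, to give the seco alkylborane F7. Pd(dppf)Cl2, AsPh3 and Cs2CO3 at 2 mM then close the ring to 31.

**Step 12.** The 1,1-disubstituted, electron-poor sulfonylacrylate may not ring-close in the polyene.
- This fallback sets out from 20 and returns at 25. The ring is closed before C13 is attached.
- Acryloyl chloride and i-Pr2NEt give the plain acrylate F8. This closes easily (second-generation Grubbs catalyst, CH2Cl2, 40 °C) to the α-unsubstituted butenolide F9.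
- A PBu3-catalysed Morita–Baylis–Hillman reaction with aqueous formaldehyde gives the hydroxymethyl butenolide F10.
- Ms2O and 2,6-lutidine at −20 °C give the allylic mesylate F11, which 22 displaces in the same flask to give 25.

**Step 4.** The Felkin selectivity of the chromium reagent may be low.
- This fallback sets out from the crude product of step 4 and returns at 8. C9 is set by hydride delivery instead of by C–C bond formation.
- The mixture of 8 and its syn C9 epimer F12 is oxidised (Dess–Martin periodinane, NaHCO3) to the cross-conjugated dienone F13.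
- Zn(BH4)2 in Et2O at −40 °C reduces the zinc chelate of the ketone and dioxolane oxygen from its open face to give the anti alcohol 8.

**Further compounds**
F1 | step 14 | (2E,4S,5Z)-6-iodohepta-2,5-dien-4-yl 2-[(methylsulfonyl)methyl]acrylate | C/C=C/[C@H](OC(=O)C(=C)CS(C)(=O)=O)/C=C(/C)I
F2 | step 14 | (5S)-5-[(1Z)-2-iodoprop-1-en-1-yl]-3-[(methylsulfonyl)methyl]furan-2(5H)-one | CS(=O)(=O)CC1=C[C@H](OC1=O)/C=C(/C)I
F3 | step 14 | diene diol from 12 (acetonide removed) | C=C/C=C(/CO[Si](c1ccccc1)(c1ccccc1)C(C)(C)C)[C@H](OC(=O)C(C)(C)O[Si](CC)(CC)CC)[C@H](O)CO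
F4 | step 14 | diene C8 aldehyde (9S) | C=C/C=C(/CO[Si](c1ccccc1)(c1ccccc1)C(C)(C)C)[C@H](OC(=O)C(C)(C)O[Si](CC)(CC)CC)C=O
F5 | step 14 | diene 1-iodoalkyl isobutyrate (both C8 epimers) | C=C/C=C(/CO[Si](c1ccccc1)(c1ccccc1)C(C)(C)C)[C@H](OC(=O)C(C)(C)O[Si](CC)(CC)CC)C(I)OC(=O)C(C)C
F6 | step 14 | seco methylene lactone (C3–C4 open; C4 iodide; C2=C3 vinyl; C6 to C9 configured as in 31) | C=C1C(=O)O[C@H](/C=C(/C)I)[C@H]1[C@H](OC(=O)C(C)C)[C@@H](OC(=O)C(C)(C)O[Si](CC)(CC)CC)/C(CO[Si](c1ccccc1)(c1ccccc1)C(C)(C)C)=C\C=C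
F7 | step 14 | seco alkylborane (9-BBN on C3 of F6) | C=C1C(=O)O[C@H](/C=C(/C)I)[C@H]1[C@H](OC(=O)C(C)C)[C@@H](OC(=O)C(C)(C)O[Si](CC)(CC)CC)/C(CO[Si](c1ccccc1)(c1ccccc1)C(C)(C)C)=C\CCB1C2CCCC1CCC2
F8 | step 12 | acrylate ester of 20 | C/C=C/[C@H](OC(=O)C=C)/C=C(/C)CC/C=C(/CO[Si](c1ccccc1)(c1ccccc1)C(C)(C)C)[C@H](OC(=O)C(C)(C)O[Si](CC)(CC)CC)[C@H]1COC(C)(C)O1
F9 | step 12 | α-unsubstituted butenolide | O=C1C=C[C@H](O1)/C=C(/C)CC/C=C(/CO[Si](c2ccccc2)(c2ccccc2)C(C)(C)C)[C@H](OC(=O)C(C)(C)O[Si](CC)(CC)CC)[C@H]2COC(C)(C)O2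
F10 | step 12 | α-(hydroxymethyl)butenolide | OCC1=C[C@H](OC1=O)/C=C(/C)CC/C=C(/CO[Si](c2ccccc2)(c2ccccc2)C(C)(C)C)[C@H](OC(=O)C(C)(C)O[Si](CC)(CC)CC)[C@H]2COC(C)(C)O2
F11 | step 12 | α-(mesyloxymethyl)butenolide | CS(=O)(=O)OCC1=C[C@H](OC1=O)/C=C(/C)CC/C=C(/CO[Si](c2ccccc2)(c2ccccc2)C(C)(C)C)[C@H](OC(=O)C(C)(C)O[Si](CC)(CC)CC)[C@H]2COC(C)(C)O2
F12 | step 4 | syn C9 epimer of 8 (1R,2Z; dioxolane 4R) | C=C/C=C(/CO[Si](c1ccccc1)(c1ccccc1)C(C)(C)C)[C@@H](O)[C@H]1COC(C)(C)O1
F13 | step 4 | cross-conjugated dienone (C9 ketone; dioxolane 4R) | C=C/C=C(/CO[Si](c1ccccc1)(c1ccccc1)C(C)(C)C)C(=O)[C@H]1COC(C)(C)O1
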